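A direct plan would make the open-chain iodo aldehyde A1 (Z-iodoalkene at C10, neopentyl aldehyde at C9) and would close the ring across C9–C10 by a CrCl2/NiCl2-mediated (Nozaki–Hiyama–Kishi) addition to the allylic alcohol A2.
Its weakest steps would be: (i) this ring closure, which would have to form an eleven-membered ring and set C9 from the remote C1 centre in the same event, with nothing that would secure 9R; (ii) the anti-carbomagnesiation–iodination of the propargylic alcohol A3, on which the Z-iodoalkene would depend; (iii) the exchanges of trityl, silyl, acetal and aryl acetate groups, which would add about six steps without adding complexity.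

The target holds a (Z)-2-ene-1,4-diol, O–C9–C10=C11–C1–O, inside its eleven-membered ring, and the route ties these two oxygens with a temporary silicon tether. The carbinol centres are set separately under reagent control, in alcohols 8 (C11, C1–C6; 1S; E-C3=C4 from a syn-carboalumination) and 12 (C7–C10; 9R), and joined as a diisopropylsilylene bis-ether. One ruthenium alkylidene then closes the seven-membered silaketal, which forms C10=C11 and can hold only the Z alkene, and the carbocycle at C6=C7, an alkene that diimide removes once the tether is cut. No organochromium ring closure, no Z-iodoalkene and no protecting-group exchange on the chain are needed, and C9 is never set during a macrocyclisation.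

Key step: step 6

Remarks on the chemistry:
- Ring atoms are numbered C1–C11 as in the name of the target (C1 bears the vanillate, C9 the acetate).
- (R)-2-(Prop-1-en-2-yl)oxirane is assumed not to be on sale as a single enantiomer and is therefore made in steps 1 and 2.
- The facial sense of the prenylboration in step 4 is taken from that of the parent B-allyl reagent of the same pinene series; the antipodal borane would be used if the sense proved opposite.

Step 1
Reactants: 1 methacrolein (2-methylprop-2-enal)
Product: 3 rac-2-(prop-1-en-2-yl)oxirane, via dimethylsulfonium methylide 2 (not isolated)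
Conditions: Me3S+ I−, NaH, DMSO/THF, 0 °C to rt; distillation
Reagents that add atoms: trimethylsulfonium iodide, C[S+](C)C.[I-]
Why: Corey–Chaykovsky epoxidation, in which the unstabilised sulfonium ylide adds to the aldehyde carbon rather than to the β-carbon of the enal and the betaine closes by 3-exo-tet displacement of dimethyl sulfide.

Step 2
Reactants: 3 rac-2-(prop-1-en-2-yl)oxirane
Product: 4 (R)-2-(prop-1-en-2-yl)oxirane
Conditions: (salen)Co(OAc) [the enantiomer that hydrolyses the S epoxide; salen = N,N′-bis(3,5-di-tert-butylsalicylidene)cyclohexane-1,2-diamine dianion] (0.5 mol %), H2O (0.55 equiv), neat, 0 °C to rt; distillation from the diol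
Reagents that add atoms: none
Why: Hydrolytic kinetic resolution of a terminal epoxide, in which two cobalt centres activate the epoxide and the hydroxide and only the S enantiomer is opened by water at its CH2 group, so the R epoxide should be recovered unchanged.

Step 3
Reactants: 5 pent-1-en-4-yne; 4 (R)-2-(prop-1-en-2-yl)oxirane
Product: 8 (3S,5E)-2,6-dimethylnona-1,5,8-trien-3-ol, via (E)-alkenyldimethylalane 6 (not isolated), via lithium alkenylaluminate 7 (not isolated)
Conditions: Me3Al (2 equiv), Cp2ZrCl2 (0.25 equiv), CH2Cl2, rt; volatiles removed; n-BuLi, hexane, 0 °C; then 4, THF, 0 °C to rt; aq. Rochelle salt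
Reagents that add atoms: trimethylaluminium, C[Al](C)C
Why: Zirconium-catalysed syn-methylalumination of the terminal alkyne (Negishi carboalumination) places methyl on C4 and aluminium on C3 on the same side, which fixes E-C3=C4, and the derived alkenylalanate should open the epoxide at its unsubstituted carbon (C2) in SN2 fashion with retention at the alkenyl carbon and without touching the C1–O bond, so the R epoxide becomes the 1S alcohol (the descriptor changes only through the priority rules).

Step 4
Reactants: 9 acrolein (prop-2-enal); 10 3-methylbuta-1,2-diene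
Product: 12 (3R)-4,4-dimethylhexa-1,5-dien-3-ol, via B-prenyldiisopinocampheylborane 11 (not isolated)
Conditions: crystalline (−)-Ipc2BH [prepared beforehand from (+)-α-pinene and BH3·SMe2], 10, THF, −25 to 0 °C; then 9, Et2O, −78 °C; NaOH, H2O2, 0 °C
Reagents that add atoms: none
Why: Asymmetric prenylboration (Brown allylboration with a γ,γ-dimethylallyl borane), in which hydroboration of the allene gives the primary prenylborane and a closed chair transition state delivers its γ-carbon to the aldehyde, creating the gem-dimethyl carbon C8 and the carbinol C9 in one bond, with the isopinocampheyl groups selecting the aldehyde face (9R expected).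

Step 5
Reactants: 12 (3R)-4,4-dimethylhexa-1,5-dien-3-ol; 8 (3S,5E)-2,6-dimethylnona-1,5,8-trien-3-ol
Product: 14 {[(3R)-4,4-dimethylhexa-1,5-dien-3-yl]oxy}{[(3S,5E)-2,6-dimethylnona-1,5,8-trien-3-yl]oxy}di(propan-2-yl)silane, via chlorosilyl ether 13 (not isolated)
Conditions: iPr2SiCl2 (3 equiv), imidazole, CH2Cl2, 0 °C to rt; excess silane removed in vacuo; then 8, imidazole, DMF, rt
Reagents that add atoms: dichlorodi(propan-2-yl)silane, CC(C)[Si](Cl)(Cl)C(C)C
Why: Stepwise silyl ether formation (installation of a temporary silicon tether), in which the hindered neopentylic alcohol 12 and an excess of the dichlorosilane should stop at the monochloride and the less hindered alcohol 8 then displaces the second chloride, so the unsymmetrical bis(alkoxy)silane forms without any change at C1 or C9.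

Step 6
Reactants: 14 {[(3R)-4,4-dimethylhexa-1,5-dien-3-yl]oxy}{[(3S,5E)-2,6-dimethylnona-1,5,8-trien-3-yl]oxy}di(propan-2-yl)silane
Product: 16 (1R,6E,9S,13Z)-2,2,6,14-tetramethyl-11,11-di(propan-2-yl)-10,12-dioxa-11-silabicyclo[7.3.2]tetradeca-3,6,13-triene, via monocyclic dioxasilepine 15 (not isolated)
Conditions: second-generation Grubbs catalyst (H2IMes)(PCy3)Cl2Ru=CHPh (10 mol % in two portions), 1,4-benzoquinone (20 mol %), toluene (1 mM), 80 °C, argon sparge
Reagents that add atoms: none
Why: Olefin metathesis by the Chauvin mechanism ([2+2] cycloaddition of a ruthenium alkylidene to an alkene, then cycloreversion), run as a temporary silicon-tethered ring-closing metathesis followed in the same flask by a macrocyclic ring-closing metathesis; both are known reaction types, the first for (Z)-2-ene-1,4-diols from bis(allyloxy)silanes and the second for eleven-membered carbocycles. The seven-membered 1,3-dioxa-2-silacycloheptene closes between the vinyl group on C9 and the isopropenyl group on C1 with loss of ethene, so C10=C11 becomes endocyclic in a ring too small to hold an E alkene, which fixes the Z geometry without reagent control. The eleven-membered carbocycle closes between the vinyl groups on C5 and C8 (bond C6=C7) with loss of a second ethene, and the geometry of this endocyclic alkene is irrelevant because step 8 removes it. No stereocentre is formed: C1 and C9 come from 8 and 12 and their C–O bonds are not touched. The step needs pairing selectivity and ring closure in preference to oligomerisation: C6 cannot reach C11 because that seven-membered ring would have to contain the E-C3=C4 alkene, C7 cannot reach C10 (cyclobutene), and the seven-membered closure at C10/C11 should outrun the eight- and eleven-membered alternatives and is irreversible once the trisubstituted alkene exists, whereas a wrongly closed disubstituted macrocycle can reopen with ethene. High dilution, the gem-dimethyl group and the tether should then favour the intramolecular C6/C7 closure, and benzoquinone should suppress migration of the skipped C3=C4/C6 diene.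

Step 7
Reactants: 16 (1R,6E,9S,13Z)-2,2,6,14-tetramethyl-11,11-di(propan-2-yl)-10,12-dioxa-11-silabicyclo[7.3.2]tetradeca-3,6,13-triene
Product: 17 (1S,2Z,4R,9E)-2,5,5,9-tetramethylcycloundeca-2,6,9-triene-1,4-diol
Conditions: HF·pyridine, pyridine/THF, 0 °C to rt
Reagents that add atoms: none
Why: Fluoride-driven cleavage of the silylene acetal (Si–F bond formation) should release both hydroxyl groups with retention, because only Si–O bonds break, and the pyridine-buffered medium should leave the acid-sensitive (Z)-ene-1,4-diol and the three alkenes untouched.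

Step 8
Reactants: 17 (1S,2Z,4R,9E)-2,5,5,9-tetramethylcycloundeca-2,6,9-triene-1,4-diol
Product: 18 (1R,2Z,4S,6E)-3,7,11,11-tetramethylcycloundeca-2,6-diene-1,4-diol
Conditions: 2-nitrobenzenesulfonohydrazide (5 equiv), Et3N, CH2Cl2, rt
Reagents that add atoms: none
Why: Diimide reduction, a concerted syn transfer of two hydrogen atoms whose rate falls steeply with alkene substitution, so the 1,2-disubstituted C6=C7 alkene should be saturated while the trisubstituted C3=C4 alkene and the trisubstituted C10=C11 alkene between the two carbinol carbons remain, and neither a hydroxyl group nor a stereocentre is affected.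

Step 9
Reactants: 19 vanillic acid
Product: 21 4-[(tert-butyldimethylsilyl)oxy]-3-methoxybenzoic acid, via bis-silylated vanillic acid 20 (not isolated)
Conditions: TBSCl (2.3 equiv), imidazole, DMF, rt; then AcOH/THF/H2O (3:1:1), rt
Reagents that add atoms: tert-butyldimethylsilyl chloride, CC(C)(C)[Si](C)(C)Cl
Why: Imidazole-promoted silylation of the phenol and the carboxyl group, followed by selective hydrolysis of the labile silyl ester under mild acid, which the aryl silyl ether should survive.

Step 10
Reactants: 18 (1R,2Z,4S,6E)-3,7,11,11-tetramethylcycloundeca-2,6-diene-1,4-diol; 21 4-[(tert-butyldimethylsilyl)oxy]-3-methoxybenzoic acid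
Product: 23 (1S,3E,9R,10Z)-9-hydroxy-4,8,8,11-tetramethylcycloundeca-3,10-dien-1-yl 4-[(tert-butyldimethylsilyl)oxy]-3-methoxybenzoate, via O-acylisourea 22 (not isolated)
Conditions: DCC (1.1 equiv), DMAP (0.1 equiv), CH2Cl2, −10 to 0 °C
Reagents that add atoms: none
Why: Steglich esterification, site-selective because the C9 hydroxyl is neopentylic (next to the C8 gem-dimethyl group) whereas the C1 hydroxyl is not, and stereoretentive because the C1–O bond is not broken.

Step 11
Reactants: 23 (1S,3E,9R,10Z)-9-hydroxy-4,8,8,11-tetramethylcycloundeca-3,10-dien-1-yl 4-[(tert-butyldimethylsilyl)oxy]-3-methoxybenzoate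
Product: 24 (1S,3E,9R,10Z)-9-acetoxy-4,8,8,11-tetramethylcycloundeca-3,10-dien-1-yl 4-[(tert-butyldimethylsilyl)oxy]-3-methoxybenzoate
Conditions: Ac2O, DMAP, pyridine, rt
Reagents that add atoms: acetic anhydride, CC(=O)OC(C)=O
Why: DMAP-catalysed acetylation of the hindered allylic alcohol with retention at C9, the phenol being blocked as its silyl ether so that only one hydroxyl group is available.

Step 12
Reactants: 24 (1S,3E,9R,10Z)-9-acetoxy-4,8,8,11-tetramethylcycloundeca-3,10-dien-1-yl 4-[(tert-butyldimethylsilyl)oxy]-3-methoxybenzoate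
Product: 25 (1S,3E,9R,10Z)-9-acetoxy-4,8,8,11-tetramethylcycloundeca-3,10-dien-1-yl 4-hydroxy-3-methoxybenzoate (CNP0124394.1)
Conditions: Bu4NF (1.1 equiv), AcOH (1.2 equiv), THF, 0 °C
Reagents that add atoms: none
Why: Fluoride desilylation of an aryl silyl ether, fast because the para-acyl phenoxide is a good leaving group on silicon, and buffered with acetic acid so that the allylic acetate and the benzoate should be neither cleaved nor shifted.

Compound list
1 | methacrolein (2-methylprop-2-enal) | CC(=C)C=O | starting material
2 | dimethylsulfonium methylide (not isolated) | C[S+](C)[CH2-] | intermediate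
3 | rac-2-(prop-1-en-2-yl)oxirane | CC(=C)C1CO1 | intermediate
4 | (R)-2-(prop-1-en-2-yl)oxirane | C=C(C)[C@@H]1CO1 | intermediate
5 | pent-1-en-4-yne | C#CCC=C | starting material
6 | dimethyl[(1E)-2-methylpenta-1,4-dien-1-yl]alane (not isolated) | C[Al](C)/C=C(\C)CC=C | intermediate
7 | lithium butyldimethyl[(1E)-2-methylpenta-1,4-dien-1-yl]aluminate (not isolated) | [Li+].CCCC[Al-](C)(C)/C=C(\C)CC=C | intermediate
8 | (3S,5E)-2,6-dimethylnona-1,5,8-trien-3-ol | C=C(C)[C@@H](O)C/C=C(\C)CC=C | intermediate
9 | acrolein (prop-2-enal) | C=CC=O | starting material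
10 | 3-methylbuta-1,2-diene | CC(C)=C=C | starting material
11 | B-(3-methylbut-2-en-1-yl)diisopinocampheylborane (not isolated) | CC(C)=CCB([C@@H]1C[C@@H]2C[C@H]([C@H]1C)C2(C)C)[C@@H]1C[C@@H]2C[C@H]([C@H]1C)C2(C)C | intermediate
12 | (3R)-4,4-dimethylhexa-1,5-dien-3-ol | C=CC(C)(C)[C@H](O)C=C | intermediate
13 | chloro{[(3R)-4,4-dimethylhexa-1,5-dien-3-yl]oxy}di(propan-2-yl)silane (not isolated) | C=CC(C)(C)[C@H](O[Si](Cl)(C(C)C)C(C)C)C=C | intermediate
14 | {[(3R)-4,4-dimethylhexa-1,5-dien-3-yl]oxy}{[(3S,5E)-2,6-dimethylnona-1,5,8-trien-3-yl]oxy}di(propan-2-yl)silane | C=CC(C)(C)[C@H](O[Si](C(C)C)(C(C)C)O[C@H](C(C)=C)C/C=C(\C)CC=C)C=C | intermediate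
15 | (4R,7S)-6-methyl-4-(2-methylbut-3-en-2-yl)-7-[(2E)-3-methylhexa-2,5-dien-1-yl]-2,2-di(propan-2-yl)-4,7-dihydro-1,3,2-dioxasilepine (not isolated) | C=CC(C)(C)[C@@H]1O[Si](C(C)C)(C(C)C)O[C@@H](C/C=C(\C)CC=C)C(C)=C1 | intermediate
16 | (1R,6E,9S,13Z)-2,2,6,14-tetramethyl-11,11-di(propan-2-yl)-10,12-dioxa-11-silabicyclo[7.3.2]tetradeca-3,6,13-triene (bridgeheads 1 and 9 are C9 and C1 of the carbocycle; C3=C4 of this name is the C6=C7 alkene of undefined geometry) | CC(C)[Si]1(C(C)C)O[C@H]2C/C=C(\C)CC=CC(C)(C)[C@H](O1)/C=C\2C | intermediate
17 | (1S,2Z,4R,9E)-2,5,5,9-tetramethylcycloundeca-2,6,9-triene-1,4-diol (C6=C7 of this name of undefined geometry) | O[C@H]1C/C=C(\C)CC=CC(C)(C)[C@H](O)/C=C\1C | intermediate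
18 | (1R,2Z,4S,6E)-3,7,11,11-tetramethylcycloundeca-2,6-diene-1,4-diol | O[C@H]1C/C=C(\C)CCCC(C)(C)[C@H](O)/C=C\1C | intermediate
19 | vanillic acid | COc1cc(C(=O)O)ccc1O | starting material
20 | tert-butyldimethylsilyl 4-[(tert-butyldimethylsilyl)oxy]-3-methoxybenzoate (not isolated) | COc1cc(C(=O)O[Si](C)(C)C(C)(C)C)ccc1O[Si](C)(C)C(C)(C)C | intermediate
21 | 4-[(tert-butyldimethylsilyl)oxy]-3-methoxybenzoic acid | COc1cc(C(=O)O)ccc1O[Si](C)(C)C(C)(C)C | intermediate
22 | O-{4-[(tert-butyldimethylsilyl)oxy]-3-methoxybenzoyl}-N,N′-dicyclohexylisourea (not isolated) | COc1cc(C(=O)OC(=NC2CCCCC2)NC2CCCCC2)ccc1O[Si](C)(C)C(C)(C)C | intermediate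
23 | (1S,3E,9R,10Z)-9-hydroxy-4,8,8,11-tetramethylcycloundeca-3,10-dien-1-yl 4-[(tert-butyldimethylsilyl)oxy]-3-methoxybenzoate | COc1cc(C(=O)O[C@H]2C/C=C(\C)CCCC(C)(C)[C@H](O)/C=C\2C)ccc1O[Si](C)(C)C(C)(C)C | intermediate
24 | (1S,3E,9R,10Z)-9-acetoxy-4,8,8,11-tetramethylcycloundeca-3,10-dien-1-yl 4-[(tert-butyldimethylsilyl)oxy]-3-methoxybenzoate | COc1cc(C(=O)O[C@H]2C/C=C(\C)CCCC(C)(C)[C@H](OC(C)=O)/C=C\2C)ccc1O[Si](C)(C)C(C)(C)C | intermediate
25 | (1S,3E,9R,10Z)-9-acetoxy-4,8,8,11-tetramethylcycloundeca-3,10-dien-1-yl 4-hydroxy-3-methoxybenzoate (CNP0124394.1) | COc1cc(C(=O)O[C@H]2C/C=C(\C)CCCC(C)(C)[C@H](OC(C)=O)/C=C\2C)ccc1O | target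

Total step count: 12. Longest linear sequence: 10 steps (1, 2, 3, 5, 6, 7, 8, 10, 11, 12); steps 4 and 9 are side branches.

Steps most likely to fail

Step 6. The second ring closure may stall at the monocycle or give oligomers, because the carbocycle has to close around a silaketal whose two chains leave the seven-membered ring on opposite faces; a crossed pairing of C6 with C10 may also compete. The fallback sets out from 14 and comes back at 17. The metathesis is run only until the seven-membered ring has closed (same catalyst, 2 mM, 40 °C) and 15 is isolated. HF·pyridine then removes the tether and gives the open-chain diol (4E,7S,8Z,10R)-4,8,11,11-tetramethyltrideca-1,4,8,12-tetraene-7,10-diol F1, in which the Z alkene is already secured. Ring-closing metathesis of this unbridged diol at 1 mM with the same catalyst should give 17.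

Step 8. Chemoselectivity may be lost if the E-configured C3=C4 alkene of the relaxed eleven-membered ring, which carries transannular strain, takes up diimide at a rate close to that of the hindered C6=C7 alkene next to quaternary C8; the reduction may also stay incomplete. The fallback sets out from 16 and comes back at 18, with the order of operations changed and a reductant of another kind. The C6=C7 alkene is hydrogenated while the silylene bridge is still in place, over RhCl(PPh3)3 (H2, 1 atm, benzene), a catalyst that selects by coordination of the less substituted alkene and that meets no free allylic hydroxyl group in this substrate. This gives (1S,3E,9R,13Z)-4,8,8,13-tetramethyl-11,11-di(propan-2-yl)-10,12-dioxa-11-silabicyclo[7.3.2]tetradeca-3,13-diene F2, and HF·pyridine as in step 7 then gives 18.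

Step 3. The vinyl epoxide may be opened at the wrong place (attack at the allylic carbon or SN2′ attack at the isopropenyl terminus), or the alkenyl transfer may be slow. The fallback sets out from 5 and comes back at 8. The alanate 7, made as in step 3, is treated with oxirane, which offers no regiochemical choice, to give (3E)-4-methylhepta-3,6-dien-1-ol F3. Dess–Martin oxidation gives (3E)-4-methylhepta-3,6-dienal F4, which is used at once, and isopropenylmagnesium bromide adds to it to give rac-(5E)-2,6-dimethylnona-1,5,8-trien-3-ol F5. A second Dess–Martin oxidation gives (5E)-2,6-dimethylnona-1,5,8-trien-3-one F6. Corey–Bakshi–Shibata reduction with (R)-1-methyl-3,3-diphenyltetrahydro-1H,3H-pyrrolo[1,2-c][1,3,2]oxazaborole (0.2 equiv) and catecholborane in toluene at −78 °C, the alkenyl group acting as the large substituent, should give 8.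

Further compounds
F1 | step 6 | (4E,7S,8Z,10R)-4,8,11,11-tetramethyltrideca-1,4,8,12-tetraene-7,10-diol | C=CC(C)(C)[C@H](O)/C=C(C)\[C@@H](O)C/C=C(\C)CC=C
F2 | step 8 | (1S,3E,9R,13Z)-4,8,8,13-tetramethyl-11,11-di(propan-2-yl)-10,12-dioxa-11-silabicyclo[7.3.2]tetradeca-3,13-diene | CC(C)[Si]1(C(C)C)O[C@H]2C/C=C(\C)CCCC(C)(C)[C@H](O1)/C=C\2C
F3 | step 3 | (3E)-4-methylhepta-3,6-dien-1-ol | OCC/C=C(\C)CC=C
F4 | step 3 | (3E)-4-methylhepta-3,6-dienal | O=CC/C=C(\C)CC=C
F5 | step 3 | rac-(5E)-2,6-dimethylnona-1,5,8-trien-3-ol | C=C(C)C(O)C/C=C(\C)CC=C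
F6 | step 3 | (5E)-2,6-dimethylnona-1,5,8-trien-3-one | C=C(C)C(=O)C/C=C(\C)CC=C
A1 | direct plan | (1Z,3S,5E)-1-iodo-2,6,10,10-tetramethyl-11-oxoundeca-1,5-dien-3-yl 4-acetoxy-3-methoxybenzoate | I/C=C(C)\[C@@H](OC(=O)c1ccc(OC(C)=O)c(OC)c1)C/C=C(\C)CCCC(C)(C)C=O
A2 | direct plan | (1S,3E,9R,10Z)-9-hydroxy-4,8,8,11-tetramethylcycloundeca-3,10-dien-1-yl 4-acetoxy-3-methoxybenzoate | COc1cc(C(=O)O[C@H]2C/C=C(\C)CCCC(C)(C)[C@H](O)/C=C\2C)ccc1OC(C)=O
A3 | direct plan | (3S,5E)-11,11-dimethoxy-6,10,10-trimethylundec-5-en-1-yn-3-ol | C#C[C@@H](O)C/C=C(\C)CCCC(C)(C)C(OC)OC
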